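**Strategy**

Ring C of the flavanone (O1, C2, C3, C4) is opened at C2–C3. C2 is benzylic to the electron-rich ring B and bound to O1, so in the open precursor it is the CH2 of an aryl 3,4-dimethoxybenzyl ether, a hydridic, doubly activated C–H site. The key step decomposes a 2-(3,4-dimethoxybenzyloxy)aryl diazomethyl ketone with a chiral dirhodium carboxylate: the carbene carbon (future C3) inserts into one enantiotopic benzylic C–H bond, closing ring C and setting (2S)-C2 in one operation. The precursor is an acyclic diazoketone on hexasubstituted ring A with the 8-OH masked as a silyl ether, made from a commercial hydroxyacetophenone by formylation, benzylation, Baeyer–Villiger oxidation and diazo transfer.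

Key step: step 6

Remark: ketone 1 and bromide 4 are taken as purchased; Rh2(BSP)4, dirhodium tetrakis[1-(benzenesulfonyl)pyrrolidine-2-carboxylate], is used as the antipode that gives (2S).

**Route**

Step 1
Reactants: 1 1-(6-hydroxy-2,3,4-trimethoxyphenyl)ethan-1-one
Product: 3 3-acetyl-2-hydroxy-4,5,6-trimethoxybenzaldehyde, via chloro(methoxy)methyl arene 2 (not isolated)
Conditions: Cl2CHOMe, TiCl4, CH2Cl2, 0 °C; then H2O (aq. HCl), 0 °C
Reagents that add atoms: dichloromethyl methyl ether ClC(Cl)OC; water O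
Why: Rieche formylation, in which the titanium phenoxide of 1 directs the electrophile from Cl2CHOMe and TiCl4 to the only unsubstituted ring carbon (ortho to OH, para to a methoxy group) and the chloro ether 2 is hydrolysed to the aldehyde on aqueous work-up.

Step 2
Reactants: 3 3-acetyl-2-hydroxy-4,5,6-trimethoxybenzaldehyde; 4 4-(bromomethyl)-1,2-dimethoxybenzene
Product: 5 3-acetyl-2-[(3,4-dimethoxyphenyl)methoxy]-4,5,6-trimethoxybenzaldehyde
Conditions: K2CO3, DMF, 50 °C
Reagents that add atoms: none
Why: Williamson ether synthesis, in which the acidic phenol flanked by two carbonyl groups is deprotonated by K2CO3 and displaces bromide from the reactive benzylic bromide, no ring carbon being free for C-alkylation.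

Step 3
Reactants: 5 3-acetyl-2-[(3,4-dimethoxyphenyl)methoxy]-4,5,6-trimethoxybenzaldehyde
Product: 7 1-{2-[(3,4-dimethoxyphenyl)methoxy]-3-hydroxy-4,5,6-trimethoxyphenyl}ethan-1-one, via aryl formate 6 (not isolated)
Conditions: mCPBA, CH2Cl2, 0 °C to rt; aq. NaHCO3 wash; then K2CO3 (cat.), MeOH, rt
Reagents that add atoms: mCPBA O=C(OO)c1cccc(Cl)c1
Why: Baeyer–Villiger (Dakin-type) oxidation, in which the electron-rich di-ortho-alkoxy aryl group of the aldehyde migrates much faster than the hindered methyl ketone reacts, and mild methanolysis of formate 6 then unveils the future 8-OH with unambiguous regiochemistry.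

Step 4
Reactants: 7 1-{2-[(3,4-dimethoxyphenyl)methoxy]-3-hydroxy-4,5,6-trimethoxyphenyl}ethan-1-one
Product: 8 1-{3-[(tert-butyldimethylsilyl)oxy]-2-[(3,4-dimethoxyphenyl)methoxy]-4,5,6-trimethoxyphenyl}ethan-1-one
Conditions: TBSCl, imidazole, DMF, rt
Reagents that add atoms: tert-butyldimethylsilyl chloride CC(C)(C)[Si](C)(C)Cl
Why: Imidazole-promoted silyl ether formation at the only free hydroxyl masks the future 8-OH with a bulky, weakly nucleophilic group that has no O–H and no activated C–H bond for the carbene of step 6.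

Step 5
Reactants: 8 1-{3-[(tert-butyldimethylsilyl)oxy]-2-[(3,4-dimethoxyphenyl)methoxy]-4,5,6-trimethoxyphenyl}ethan-1-one
Product: 10 1-{3-[(tert-butyldimethylsilyl)oxy]-2-[(3,4-dimethoxyphenyl)methoxy]-4,5,6-trimethoxyphenyl}-2-diazoethan-1-one, via trifluoroacetyl ketone 9 (not isolated)
Conditions: LiN(SiMe3)2, THF, −78 °C; CF3CO2CH2CF3, −78 °C; aq. HCl quench; then MsN3, Et3N, H2O, MeCN, rt
Reagents that add atoms: 2,2,2-trifluoroethyl trifluoroacetate O=C(OCC(F)(F)F)C(F)(F)F (atoms retained only in 9); methanesulfonyl azide CS(=O)(=O)N=[N+]=[N-]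
Why: Regitz-type detrifluoroacetylative diazo transfer, in which the kinetic lithium enolate of the methyl ketone is C-trifluoroacetylated and the activated 1,3-diketone 9 takes the diazo group from mesyl azide with loss of the trifluoroacetyl group as the N-acylsulfonamide.

Step 6
Reactants: 10 1-{3-[(tert-butyldimethylsilyl)oxy]-2-[(3,4-dimethoxyphenyl)methoxy]-4,5,6-trimethoxyphenyl}-2-diazoethan-1-one
Product: 11 (2S)-8-[(tert-butyldimethylsilyl)oxy]-2-(3,4-dimethoxyphenyl)-5,6,7-trimethoxy-2,3-dihydro-4H-chromen-4-one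
Conditions: Rh2(BSP)4 (2 mol %, antipode chosen for the C2 configuration of 11), CH2Cl2, slow addition of 10, 0 °C to rt
Reagents that add atoms: none
Why: The dirhodium tetracarboxylate expels N2 from 10 to give an electrophilic rhodium-bound carbene at the future C3, which inserts into a benzylic C–H bond of the OCH2Ar group through a concerted, hydride-transfer-like three-centre transition state with retention at carbon, forming the C3–C2 bond. The closest known reaction type is the dirhodium-carboxylate-catalysed intramolecular C–H insertion of 2-alkoxyphenyl diazomethyl ketones to chroman-4-ones, including its enantioselective form with chiral N-sulfonylprolinate ligands. Ring C closes as a six-membered ring by formal 1,6-C–H insertion, the usually preferred five-membered closure being impossible because the fifth atom from the carbene carbon is the ether oxygen O1, which carries no hydrogen. The only new stereocentre, C2, arises from the choice between the two enantiotopic benzylic hydrogens and is controlled solely by the chiral carboxylate ligands of the catalyst, the substrate being achiral. The step needs C–H insertion to win over oxonium ylide formation at O1 followed by [1,2]-benzyl shift to a benzofuranone, over insertion into the C–H bonds of the C5 methoxy group and over reaction at the 8-oxygen. The benzylic C–H bond should be preferred because it is activated by both O1 and the 3,4-dimethoxyphenyl ring, a rhodium carboxylate favours insertion over ylide formation more than a copper catalyst does, the methoxy C–H bonds are primary and unactivated, and the silyl ether offers neither an O–H nor an activated C–H bond.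

Step 7
Reactants: 11 (2S)-8-[(tert-butyldimethylsilyl)oxy]-2-(3,4-dimethoxyphenyl)-5,6,7-trimethoxy-2,3-dihydro-4H-chromen-4-one
Product: 12 (2S)-2-(3,4-dimethoxyphenyl)-8-hydroxy-5,6,7-trimethoxy-2,3-dihydro-4H-chromen-4-one
Conditions: HF·pyridine, THF, 0 °C to rt
Reagents that add atoms: none
Why: Fluoride-mediated desilylation of the aryl silyl ether under mildly acidic conditions avoids the phenoxide or enolate that could open ring C by retro-oxa-Michael reaction, so the C2 configuration should be preserved.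

**Compound list**

1 | 1-(6-hydroxy-2,3,4-trimethoxyphenyl)ethan-1-one | CC(=O)c1c(O)cc(OC)c(OC)c1OC | starting material
2 | 1-{3-[chloro(methoxy)methyl]-2-hydroxy-4,5,6-trimethoxyphenyl}ethan-1-one | CC(=O)c1c(O)c(C(Cl)OC)c(OC)c(OC)c1OC | intermediate
3 | 3-acetyl-2-hydroxy-4,5,6-trimethoxybenzaldehyde | CC(=O)c1c(O)c(C=O)c(OC)c(OC)c1OC | intermediate
4 | 4-(bromomethyl)-1,2-dimethoxybenzene | COc1ccc(CBr)cc1OC | starting material
5 | 3-acetyl-2-[(3,4-dimethoxyphenyl)methoxy]-4,5,6-trimethoxybenzaldehyde | CC(=O)c1c(OCc2ccc(OC)c(OC)c2)c(C=O)c(OC)c(OC)c1OC | intermediate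
6 | 3-acetyl-2-[(3,4-dimethoxyphenyl)methoxy]-4,5,6-trimethoxyphenyl formate | CC(=O)c1c(OCc2ccc(OC)c(OC)c2)c(OC=O)c(OC)c(OC)c1OC | intermediate
7 | 1-{2-[(3,4-dimethoxyphenyl)methoxy]-3-hydroxy-4,5,6-trimethoxyphenyl}ethan-1-one | CC(=O)c1c(OCc2ccc(OC)c(OC)c2)c(O)c(OC)c(OC)c1OC | intermediate
8 | 1-{3-[(tert-butyldimethylsilyl)oxy]-2-[(3,4-dimethoxyphenyl)methoxy]-4,5,6-trimethoxyphenyl}ethan-1-one | CC(=O)c1c(OCc2ccc(OC)c(OC)c2)c(O[Si](C)(C)C(C)(C)C)c(OC)c(OC)c1OC | intermediate
9 | 1-{3-[(tert-butyldimethylsilyl)oxy]-2-[(3,4-dimethoxyphenyl)methoxy]-4,5,6-trimethoxyphenyl}-4,4,4-trifluorobutane-1,3-dione | O=C(CC(=O)C(F)(F)F)c1c(OCc2ccc(OC)c(OC)c2)c(O[Si](C)(C)C(C)(C)C)c(OC)c(OC)c1OC | intermediate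
10 | 1-{3-[(tert-butyldimethylsilyl)oxy]-2-[(3,4-dimethoxyphenyl)methoxy]-4,5,6-trimethoxyphenyl}-2-diazoethan-1-one | [N-]=[N+]=CC(=O)c1c(OCc2ccc(OC)c(OC)c2)c(O[Si](C)(C)C(C)(C)C)c(OC)c(OC)c1OC | intermediate
11 | (2S)-8-[(tert-butyldimethylsilyl)oxy]-2-(3,4-dimethoxyphenyl)-5,6,7-trimethoxy-2,3-dihydro-4H-chromen-4-one | COc1ccc([C@@H]2CC(=O)c3c(c(O[Si](C)(C)C(C)(C)C)c(OC)c(OC)c3OC)O2)cc1OC | intermediate
12 | (2S)-2-(3,4-dimethoxyphenyl)-8-hydroxy-5,6,7-trimethoxy-2,3-dihydro-4H-chromen-4-one | COc1ccc([C@@H]2CC(=O)c3c(c(O)c(OC)c(OC)c3OC)O2)cc1OC | target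

**Step count and risks**

Total step count: 7. Longest linear sequence: 7 steps (1 to 12; bromide 4 enters in step 2).

Steps most likely to fail:

Step 6. The carbene may be captured by the lone pair of the ether oxygen O1, giving an oxonium ylide that undergoes [1,2]-benzyl shift, and the catalyst may discriminate poorly between the two enantiotopic benzylic hydrogens. The fallback builds ring C first and adds ring B by enantioselective conjugate addition. It sets out from aldehyde 3. Dakin oxidation (H2O2, aq. NaOH) would give the catechol ketone 1-(2,3-dihydroxy-4,5,6-trimethoxyphenyl)ethan-1-one F1. TBSCl and imidazole would silylate its non-chelated hydroxyl to 1-{3-[(tert-butyldimethylsilyl)oxy]-2-hydroxy-4,5,6-trimethoxyphenyl}ethan-1-one F2. N,N-Dimethylformamide dimethyl acetal (neat, 90 °C) would give the enaminone (2E)-1-{3-[(tert-butyldimethylsilyl)oxy]-2-hydroxy-4,5,6-trimethoxyphenyl}-3-(dimethylamino)prop-2-en-1-one F3. Dilute HCl in CH2Cl2 at rt would cyclise it to the chromone 8-[(tert-butyldimethylsilyl)oxy]-5,6,7-trimethoxy-4H-chromen-4-one F4. Addition of (3,4-dimethoxyphenyl)boronic acid under Pd(OCOCF3)2 with the enantiomer of 4-tert-butyl-2-(pyridin-2-yl)-4,5-dihydrooxazole matched to the (2S) product (NH4PF6, H2O, 1,2-dichloroethane, 60 °C) should then give 11, where the route is rejoined.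

Step 5. C-Trifluoroacetylation of the hindered, doubly ortho-substituted enolate may be incomplete, or the diketone may undergo retro-Claisen cleavage before the diazo group is transferred. The fallback introduces the diazo group by substitution and sets out from ketone 8. LiN(SiMe3)2 and Me3SiCl (THF, −78 °C) would give the trimethylsilyl enol ether tert-butyl{2-[(3,4-dimethoxyphenyl)methoxy]-4,5,6-trimethoxy-3-[1-(trimethylsilyloxy)ethenyl]phenoxy}dimethylsilane F5. NBS at −78 °C would convert it to the bromoketone 2-bromo-1-{3-[(tert-butyldimethylsilyl)oxy]-2-[(3,4-dimethoxyphenyl)methoxy]-4,5,6-trimethoxyphenyl}ethan-1-one F6. N,N'-Ditosylhydrazine with DBU in THF at 0 °C (N-alkylation, then twofold loss of sulfinate) should return diazoketone 10.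

Step 1. TiCl4 may cleave the methoxy group next to the acetyl group by chelation, and the acyl-deactivated ring may react sluggishly. The fallback brings in the future 8-oxygen through a bromide and sets out from 1. NBS in MeCN would brominate the single free ring position to give 1-(3-bromo-2-hydroxy-4,5,6-trimethoxyphenyl)ethan-1-one F7. Alkylation with bromide 4 (K2CO3, DMF) would give 1-{3-bromo-2-[(3,4-dimethoxyphenyl)methoxy]-4,5,6-trimethoxyphenyl}ethan-1-one F8. Miyaura borylation (B2pin2, KOAc, Pd(OAc)2, SPhos, dioxane, 90 °C) would give the boronate 1-{2-[(3,4-dimethoxyphenyl)methoxy]-4,5,6-trimethoxy-3-(4,4,5,5-tetramethyl-1,3,2-dioxaborolan-2-yl)phenyl}ethan-1-one F9. Oxidation with NaBO3·4H2O in THF/H2O should give phenol 7, where the route is rejoined.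

**Further compounds**

F1 | step 6 | 1-(2,3-dihydroxy-4,5,6-trimethoxyphenyl)ethan-1-one | CC(=O)c1c(O)c(O)c(OC)c(OC)c1OC
F2 | step 6 | 1-{3-[(tert-butyldimethylsilyl)oxy]-2-hydroxy-4,5,6-trimethoxyphenyl}ethan-1-one | CC(=O)c1c(O)c(O[Si](C)(C)C(C)(C)C)c(OC)c(OC)c1OC
F3 | step 6 | (2E)-1-{3-[(tert-butyldimethylsilyl)oxy]-2-hydroxy-4,5,6-trimethoxyphenyl}-3-(dimethylamino)prop-2-en-1-one | CN(C)/C=C/C(=O)c1c(O)c(O[Si](C)(C)C(C)(C)C)c(OC)c(OC)c1OC
F4 | step 6 | 8-[(tert-butyldimethylsilyl)oxy]-5,6,7-trimethoxy-4H-chromen-4-one | O=c1ccoc2c(O[Si](C)(C)C(C)(C)C)c(OC)c(OC)c(OC)c12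
F5 | step 5 | tert-butyl{2-[(3,4-dimethoxyphenyl)methoxy]-4,5,6-trimethoxy-3-[1-(trimethylsilyloxy)ethenyl]phenoxy}dimethylsilane | C=C(O[Si](C)(C)C)c1c(OCc2ccc(OC)c(OC)c2)c(O[Si](C)(C)C(C)(C)C)c(OC)c(OC)c1OC
F6 | step 5 | 2-bromo-1-{3-[(tert-butyldimethylsilyl)oxy]-2-[(3,4-dimethoxyphenyl)methoxy]-4,5,6-trimethoxyphenyl}ethan-1-one | BrCC(=O)c1c(OCc2ccc(OC)c(OC)c2)c(O[Si](C)(C)C(C)(C)C)c(OC)c(OC)c1OC
F7 | step 1 | 1-(3-bromo-2-hydroxy-4,5,6-trimethoxyphenyl)ethan-1-one | CC(=O)c1c(O)c(Br)c(OC)c(OC)c1OC
F8 | step 1 | 1-{3-bromo-2-[(3,4-dimethoxyphenyl)methoxy]-4,5,6-trimethoxyphenyl}ethan-1-one | CC(=O)c1c(OCc2ccc(OC)c(OC)c2)c(Br)c(OC)c(OC)c1OC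
F9 | step 1 | 1-{2-[(3,4-dimethoxyphenyl)methoxy]-4,5,6-trimethoxy-3-(4,4,5,5-tetramethyl-1,3,2-dioxaborolan-2-yl)phenyl}ethan-1-one | CC(=O)c1c(OCc2ccc(OC)c(OC)c2)c(B2OC(C)(C)C(C)(C)O2)c(OC)c(OC)c1OC
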